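A direct plan would build ring A by a Danheiser-type benzannulation: acyloxycyclobutenone A2, reached in four steps from squarate A1, would be heated with the silylated methoxyalkynyl carbinol A3 to give arene A4, which would be desilylated, oxidized to the enone and freed of its tert-butyl ether. Its weakest steps would be the benzannulation (unprecedented for a 4-acyloxycyclobutenone; the vinylketene must meet a labile ynol ether in one [2+2] orientation), the passage from A1 to A2 (two hydride reductions and a transposition: length without complexity), and the three closing adjustments, during which the ester could migrate to a neighbouring phenol or acid could close the chalcone to a flavanone.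

The new route cuts ring A (C1' bears the cinnamoyl group, C2'–C6' follow through the ester carbon C3') into two three-carbon pieces. C2'–C3'–C4' would come from tartronic acid as an acyloxymalonyl dichloride that is symmetric about C3' and already carries the (S)-2-methylbutanoate; C5'–C6'–C1' would come from the silyl dienol ether of a β-methoxy styryl dienone. One [3+3] double C-acylation (C4'–C5', then Claisen-type closure C1'–C2'), modelled on the biosynthetic malonyl extension and folding, should give the target itself: the symmetry of the dichloride settles the regiochemistry, the enol ether becomes the 6'-methoxy group and the two chlorocarbonyl carbons become the free 2'- and 4'-hydroxyls. No four-membered ring, ynol ether, protecting group or late oxidation remains.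

Key step: step 7

Remark: the geometry of the silyl enol ether double bond of the diene is left open, because that carbon becomes aromatic C1'.

Step 1
Reactants: 1 (S)-2-methylbutanoic acid
Product: 2 (S)-2-methylbutanoyl chloride
Conditions: (COCl)2 (1.2 equiv), DMF (cat.), CH2Cl2, 0 °C → rt; concentrated cold, used crude
Reagents that add atoms: oxalyl chloride, O=C(Cl)C(=O)Cl
Why: Acid chloride formation through the Vilsmeier-type chloroiminium ion is base-free, so no ketene can form and the (S)-α-carbon should be retained; no new stereocenter.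

Step 2
Reactants: 2 (S)-2-methylbutanoyl chloride; 3 tartronic acid (2-hydroxypropanedioic acid)
Product: 4 2-{[(2S)-2-methylbutanoyl]oxy}propanedioic acid
Conditions: 3 (1.2 equiv), 1,4-dioxane, 50 °C, N2 sweep; H2O, extraction (EtOAc)
Reagents that add atoms: none
Why: Base-free O-acylation of an α-hydroxy acid by an acid chloride (the reaction type that gives O-acylmandelic acids): HCl is swept out, any mixed anhydride is hydrolysed in the work-up, the absence of base excludes a ketene and keeps the (S)-center, and the malonate carbon is not stereogenic.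

Step 3
Reactants: 4 2-{[(2S)-2-methylbutanoyl]oxy}propanedioic acid
Product: 5 2-{[(2S)-2-methylbutanoyl]oxy}propanedioyl dichloride
Conditions: (COCl)2 (2.5 equiv), DMF (cat.), CH2Cl2, 0 °C → rt; volatiles removed at rt, used at once as a CH2Cl2 solution
Reagents that add atoms: oxalyl chloride, O=C(Cl)C(=O)Cl
Why: Chloroiminium-catalysed conversion of both carboxyl groups at or below room temperature stays under the decarboxylation threshold of a malonic acid and uses no base, so neither the chlorocarbonyl ketene nor epimerization is expected.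

Step 4
Reactants: 6 (E)-4-methoxypent-3-en-2-one; 7 benzaldehyde
Product: 10 (4E)-1-hydroxy-5-methoxy-1-phenylhex-4-en-3-one (racemic), via lithium enolate 8 (not isolated), via lithium aldolate 9 (not isolated)
Conditions: LiN(i-Pr)2 (1.05 equiv, commercial solution), THF, −78 °C; 7, −78 °C; aq. NH4Cl
Reagents that add atoms: none
Why: Kinetic deprotonation of the vinylogous ester at its α'-methyl group and addition of the cross-conjugated lithium enolate to the aldehyde (directed aldol reaction); the carbinol center is racemic and is removed in step 5.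

Step 5
Reactants: 10 (4E)-1-hydroxy-5-methoxy-1-phenylhex-4-en-3-one
Product: 12 (1E,4E)-5-methoxy-1-phenylhexa-1,4-dien-3-one, via β-mesyloxy ketone 11 (not isolated)
Conditions: MsCl (1.3 equiv), Et3N (3 equiv), CH2Cl2, 0 °C → rt
Reagents that add atoms: none
Why: Mesylation and E1cB elimination under basic conditions should give the thermodynamically favoured (E)-styryl ketone and avoid the acid-catalysed oxa-Michael closure of 10 to a dihydropyranone; the stereocenter is erased.

Step 6
Reactants: 12 (1E,4E)-5-methoxy-1-phenylhexa-1,4-dien-3-one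
Product: 14 trimethyl{[(1E)-5-methoxy-1-phenylhexa-1,3,5-trien-3-yl]oxy}silane, via lithium dienolate 13 (not isolated)
Conditions: LiN(i-Pr)2 (1.1 equiv, commercial solution), THF, −78 °C; Me3SiCl (1.3 equiv), −78 → 0 °C; pentane, filtration under argon, used crude
Reagents that add atoms: chlorotrimethylsilane, C[Si](C)(C)Cl
Why: Both α-positions of 12 are vinylic, so the amide base should remove a γ-proton from the methyl group of the β-methoxy enone and the extended enolate should be silylated on oxygen, as in the known γ-deprotonation and O-silylation of β-methoxy-α,β-unsaturated esters; no stereocenter is formed.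

Step 7
Reactants: 5 2-{[(2S)-2-methylbutanoyl]oxy}propanedioyl dichloride; 14 trimethyl{[(1E)-5-methoxy-1-phenylhexa-1,3,5-trien-3-yl]oxy}silane
Product: 17 3-[(E)-cinnamoyl]-2,6-dihydroxy-4-methoxyphenyl (2S)-2-methylbutanoate (CNP0173852.1), via β-keto acid chloride 15 (not isolated), via cyclohexenedione 16 (not isolated)
Conditions: 14 added slowly to 5 (1.1 equiv), CH2Cl2 (0.02 M), −78 °C; then −78 → 20 °C, 12 h; pH 7 phosphate buffer
Reagents that add atoms: none
Why: Proposed new method: the closest known reaction types are the Effenberger cyclization (double C-acylation of an enol ether by malonyl dichloride to a cyclohexane-1,3,5-trione) and the uncatalysed γ-C-acylation of Chan-type silyl dienol ethers by acid chlorides, but an acyloxymalonyl dichloride and an acyclic 2-methoxy-4-silyloxy diene have not been combined, so the step is put forward on mechanistic grounds. The terminal CH2 of 14, activated by both oxygens, should attack one of the two equivalent chlorocarbonyl groups of 5 at −78 °C with loss of Me3SiCl, forming C4'–C5' and β-keto acid chloride 15 before any HCl is present that could hydrolyse the diene. On warming, 15 in its enol form is a 1-hydroxy-3-methoxy diene whose terminal carbon C1' should attack the second chlorocarbonyl group in a 6-(enolendo)-exo-trig Claisen-type C-acylation (the α-oxoketene, if it forms by loss of HCl, would close at the same carbon), forming C1'–C2' and closing ring A as dione 16, which aromatizes by enolization to the hydrogen-bonded 2'-hydroxy ketone 17. No stereocenter is formed (C3' becomes aromatic), and the base-free conditions should leave the ester on O3' and its (S)-α-carbon untouched. The selectivities needed are C- over O-acylation in the ring closure and the placement of five substituents: the methyl ether blocks the only oxygen that could close a pyranone and should survive as the 6'-methoxy group because aromatization outruns demethylation, and since 5 is symmetric about C3' either order of the two C–C bond formations gives the same arene, with the ester between the two new hydroxyls.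

**Compound list**

1 | (S)-2-methylbutanoic acid | CC[C@H](C)C(=O)O | starting material
2 | (S)-2-methylbutanoyl chloride | CC[C@H](C)C(=O)Cl | intermediate
3 | tartronic acid (2-hydroxypropanedioic acid) | OC(C(=O)O)C(=O)O | starting material
4 | 2-{[(2S)-2-methylbutanoyl]oxy}propanedioic acid | CC[C@H](C)C(=O)OC(C(=O)O)C(=O)O | intermediate
5 | 2-{[(2S)-2-methylbutanoyl]oxy}propanedioyl dichloride | CC[C@H](C)C(=O)OC(C(=O)Cl)C(=O)Cl | intermediate
6 | (E)-4-methoxypent-3-en-2-one | CO/C(C)=C/C(C)=O | starting material
7 | benzaldehyde | O=Cc1ccccc1 | starting material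
8 | lithium (3E)-4-methoxypenta-1,3-dien-2-olate (not isolated) | CO/C(C)=C/C(=C)[O-].[Li+] | intermediate
9 | lithium (4E)-5-methoxy-3-oxo-1-phenylhex-4-en-1-olate (racemic, not isolated) | CO/C(C)=C/C(=O)CC([O-])c1ccccc1.[Li+] | intermediate
10 | (4E)-1-hydroxy-5-methoxy-1-phenylhex-4-en-3-one (racemic) | CO/C(C)=C/C(=O)CC(O)c1ccccc1 | intermediate
11 | (4E)-5-methoxy-3-oxo-1-phenylhex-4-en-1-yl methanesulfonate (racemic, not isolated) | CO/C(C)=C/C(=O)CC(OS(C)(=O)=O)c1ccccc1 | intermediate
12 | (1E,4E)-5-methoxy-1-phenylhexa-1,4-dien-3-one | CO/C(C)=C/C(=O)/C=C/c1ccccc1 | intermediate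
13 | lithium (1E)-5-methoxy-1-phenylhexa-1,3,5-trien-3-olate (not isolated) | C=C(OC)C=C([O-])/C=C/c1ccccc1.[Li+] | intermediate
14 | trimethyl{[(1E)-5-methoxy-1-phenylhexa-1,3,5-trien-3-yl]oxy}silane (either geometry at C3=C4) | C=C(OC)C=C(O[Si](C)(C)C)/C=C/c1ccccc1 | intermediate
15 | (8E)-1-chloro-5-methoxy-1,3,7-trioxo-9-phenylnona-5,8-dien-2-yl (2S)-2-methylbutanoate (not isolated; either configuration at C2, either geometry at C5=C6) | CC[C@H](C)C(=O)OC(C(=O)Cl)C(=O)CC(OC)=CC(=O)/C=C/c1ccccc1 | intermediate
16 | 3-[(E)-cinnamoyl]-4-methoxy-2,6-dioxocyclohex-3-en-1-yl (2S)-2-methylbutanoate (not isolated; either configuration at the ring carbon) | CC[C@H](C)C(=O)OC1C(=O)CC(OC)=C(C(=O)/C=C/c2ccccc2)C1=O | intermediate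
17 | 3-[(E)-cinnamoyl]-2,6-dihydroxy-4-methoxyphenyl (2S)-2-methylbutanoate (CNP0173852.1) | CC[C@H](C)C(=O)Oc1c(O)cc(OC)c(C(=O)/C=C/c2ccccc2)c1O | target

**Step count and risks**

Total: 7 steps. Longest linear sequence: 4 steps (6 → 10 → 12 → 14 → 17; the branch 1 → 2 → 4 → 5 → 17 is equally long).

Steps most likely to fail:

1. Step 7 (proposed new method). The second C-acylation may not follow the first, so that the open-chain acid chloride oligomerizes through its ketene or acylates the phenols of the product; HCl may also close the chalcone to a flavanone. The fallback sets out from 14 (and uses 2) and comes back at 17. It makes the two C–C bonds in separate, known operations with the C3' oxygen as a benzyl ether and attaches the ester last. Diethyl 2-(benzyloxy)malonate would be half-saponified (KOH, 1 equiv, EtOH) to 2-(benzyloxy)-3-ethoxy-3-oxopropanoic acid F1 and converted ((COCl)2, cat. DMF) into ethyl 2-(benzyloxy)-3-chloro-3-oxopropanoate F2. Uncatalysed γ-C-acylation of 14 by F2 (CH2Cl2, −78 → 20 °C) would give ethyl (8E)-2-(benzyloxy)-5-methoxy-3,7-dioxo-9-phenylnona-5,8-dienoate F3. Its dianion (NaH, THF, 0 °C → rt) would close ring A by Claisen condensation to 3'-benzyloxy-2',4'-dihydroxy-6'-methoxychalcone F4. BCl3/C6HMe5 (CH2Cl2, −78 °C) would give 2',3',4'-trihydroxy-6'-methoxychalcone F5. MOMCl/i-Pr2NEt (1 equiv) would cap the most acidic 4'-hydroxyl to give 2',3'-dihydroxy-6'-methoxy-4'-(methoxymethoxy)chalcone F6. Acid chloride 2 with pyridine would acylate the 3'-hydroxyl, the 2'-hydroxyl being chelated, to give 3-[(E)-cinnamoyl]-2-hydroxy-4-methoxy-6-(methoxymethoxy)phenyl (2S)-2-methylbutanoate F7. CF3CO2H/CH2Cl2 at 0 °C would remove the MOM group and give 17.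

2. Step 3. The dichloride may lose HCl to the chlorocarbonyl ketene and oligomerize, or a half-converted acid may decarboxylate, during chlorination or concentration. The fallback sets out from 4 and comes back at 5. Both carboxyl groups would be silylated with N,O-bis(trimethylsilyl)acetamide to bis(trimethylsilyl) 2-{[(2S)-2-methylbutanoyl]oxy}propanedioate F8. Treatment of the silyl ester with (COCl)2/cat. DMF at 0 °C should give 5 without free HCl, and the solution would go directly into step 7.

3. Step 2. O-Acylation of the poorly soluble, deactivated hydroxyl may be slow or incomplete, with mixed-anhydride formation at the carboxyl groups. The fallback sets out from 1 and comes back at 4. Dibenzyl malonate would be converted (4-acetamidobenzenesulfonyl azide, Et3N, MeCN) into dibenzyl 2-diazopropanedioate F9. O–H insertion of its carbenoid into acid 1 (Rh2(OAc)4 cat., CH2Cl2, rt → 40 °C) would give dibenzyl 2-{[(2S)-2-methylbutanoyl]oxy}propanedioate F10. Hydrogenolysis (H2, Pd/C, EtOAc) would give 4. The acid is never activated in this sequence, so its (S)-center cannot epimerize.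

**Further compounds**

F1 | step 7 | 2-(benzyloxy)-3-ethoxy-3-oxopropanoic acid (racemic) | CCOC(=O)C(OCc1ccccc1)C(=O)O
F2 | step 7 | ethyl 2-(benzyloxy)-3-chloro-3-oxopropanoate (racemic) | CCOC(=O)C(OCc1ccccc1)C(=O)Cl
F3 | step 7 | ethyl (8E)-2-(benzyloxy)-5-methoxy-3,7-dioxo-9-phenylnona-5,8-dienoate | CCOC(=O)C(OCc1ccccc1)C(=O)CC(OC)=CC(=O)/C=C/c1ccccc1
F4 | step 7 | (E)-1-[3-(benzyloxy)-2,4-dihydroxy-6-methoxyphenyl]-3-phenylprop-2-en-1-one | COc1cc(O)c(OCc2ccccc2)c(O)c1C(=O)/C=C/c1ccccc1
F5 | step 7 | (E)-3-phenyl-1-(2,3,4-trihydroxy-6-methoxyphenyl)prop-2-en-1-one | COc1cc(O)c(O)c(O)c1C(=O)/C=C/c1ccccc1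
F6 | step 7 | (E)-1-[2,3-dihydroxy-6-methoxy-4-(methoxymethoxy)phenyl]-3-phenylprop-2-en-1-one | COCOc1cc(OC)c(C(=O)/C=C/c2ccccc2)c(O)c1O
F7 | step 7 | 3-[(E)-cinnamoyl]-2-hydroxy-4-methoxy-6-(methoxymethoxy)phenyl (2S)-2-methylbutanoate | CC[C@H](C)C(=O)Oc1c(OCOC)cc(OC)c(C(=O)/C=C/c2ccccc2)c1O
F8 | step 3 | bis(trimethylsilyl) 2-{[(2S)-2-methylbutanoyl]oxy}propanedioate | CC[C@H](C)C(=O)OC(C(=O)O[Si](C)(C)C)C(=O)O[Si](C)(C)C
F9 | step 2 | dibenzyl 2-diazopropanedioate | [N-]=[N+]=C(C(=O)OCc1ccccc1)C(=O)OCc1ccccc1
F10 | step 2 | dibenzyl 2-{[(2S)-2-methylbutanoyl]oxy}propanedioate | CC[C@H](C)C(=O)OC(C(=O)OCc1ccccc1)C(=O)OCc1ccccc1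
A1 | direct plan | di-tert-butyl squarate (3,4-di-tert-butoxycyclobut-3-ene-1,2-dione) | CC(C)(C)OC1=C(OC(C)(C)C)C(=O)C1=O
A2 | direct plan | 2-tert-butoxy-4-oxocyclobut-2-en-1-yl (S)-2-methylbutanoate | CC[C@H](C)C(=O)OC1C(=O)C=C1OC(C)(C)C
A3 | direct plan | (E)-tert-butyl[(1-methoxy-5-phenylpent-4-en-1-yn-3-yl)oxy]dimethylsilane (racemic) | COC#CC(O[Si](C)(C)C(C)(C)C)/C=C/c1ccccc1
A4 | direct plan | 6-tert-butoxy-3-[(E)-1-(tert-butyldimethylsilyloxy)-3-phenylprop-2-en-1-yl]-2-hydroxy-4-methoxyphenyl (S)-2-methylbutanoate | CC[C@H](C)C(=O)Oc1c(OC(C)(C)C)cc(OC)c(C(O[Si](C)(C)C(C)(C)C)/C=C/c2ccccc2)c1O
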